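(The readings are calculated with constants of no real substance; scatter was added.)

A flask that stops looks like a flask at equilibrium, and that look is the pitfall here.

| flask | D | L | E | Z | remark | time | volume of the second phase over the first |
|---|---|---|---|---|---|---|---|
| north | 0.067 M | 1 equiv | 2 mM | 1 mol% | run made earlier |  |  |
| west | 0.15 M | 1 equiv | 2 mM | 1 mol% | run made earlier |  |  |
| flask | 0.10 M | 1.00 equiv | 2.00 mM | 1 mol% |  | 5.0 d | 1.0 |

| run | time / d | D / % | Q / % |
|---|---|---|---|
| north | 0.625 | 56.5 | 42.6 |
| north | 1.25 | 56.9 | 43.9 |
| north | 1.67 | 57.2 | 43.5 |
| north | 2.50 | 56.7 | 43.5 |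
| north | 3.00 | 57.1 | 42.9 |
| west | 0.250 | 29.3 | 71.3 |
| west | 0.417 | 26.1 | 74.1 |
| west | 0.833 | 24.9 | 75.8 |
| west | 1.67 | 24.6 | 75.1 |
| west | 3.00 | 24.2 | 75.3 |

(scatter of a reading: 0.5 percentage points)

- charges count per volume of the first phase; a concentration in a rate is the amount of a species over the volume of its own phase; every rate counts per litre of the first phase
- the earlier runs hold the two phases in the same ratio of volumes as the flask asked about

- conversion of D at 5.0 d
- amount of Q at 5.0 d, in percent of the D charged

Begin with the main step by itself: Z turns D into Q, L is spent with it, and you reckon on full conversion. The readings refuse this, for in the west run D falls to 29.3% by 0.250 d and still stands at 24.2% at 3.00 d. An equilibrium of D with Q, first order each way, is no rescue: it wants one ratio of Q to D in both runs, yet the last readings give 0.751 north and 3.11 west.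

So add catalyst deactivation. Suppose each Z is lost to one E, the rate of a turn going with L and the rate of a loss going with E, so that a run stops with E down by the Z charged. With L tracking D, the log of D's fall then grows in proportion to the log of E's fall. That proportion, read from the plateau readings of D as 1.38 in the north run, is the race ratio, the log of D's fall over the log of E's fall. The west run reads 1.01. In the flask E's log fall is 0.693, so these two ratios give 61.6% and 50.3% conversion.

The north ratio stands higher than the west one, so something more is at work. I leave it unnamed and interpolate on the catalyst charged: 1.23 for the flask, hence 57.4% conversion.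

The forecast says 60.5% conversion and 60.5% of Q, above my figure, on the ground that “The two readings bracket the answer”.

The flask gives 58.1% conversion and 58.1% of Q, 0.7 percentage points above my reckoning.

    D + J → Q + Z (k = 0.290 M⁻¹ s⁻¹)
    Z + E → G (k = 0.180 M⁻¹ s⁻¹)
    Z + L ⇌ J + X (K = 1.90, k = 0.300 M⁻¹ s⁻¹)

The flask's own race ratio comes to 1.26, higher than the west reading and lower than the north one. For a neighbour flask with 0.6 mol% of Z, the north ratio gives 38.8% conversion, and that neighbour stands at 39.9%. The flask itself has come to rest: at 0.500 d Z and J hold 0.286% and 0.170% of the catalyst, and at 2.50 d G holds 100%. Ten times the time changes nothing: at 50.0 d the conversion in the flask stands at 58.1%.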